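**Strategy.** The oxolane ring is disconnected at O1–C2 (ring oxygen to the aryl-bearing carbon) and C3–C4 (carbinol carbon to the benzyl-bearing carbon). The key step, a palladium-catalysed asymmetric (3+2) cycloaddition, joins the O1–C5–C4 dipole of 2-vinyloxirane to the C2=C3 double bond of a benzylidene Meldrum's acid and closes the ring in one operation. It exploits the 1,3-relation of O1 and C4 and the fully substituted C3 flanked by the benzylic C2. The precursor pair is achiral or racemic. C3 arrives as a spiro malonate carbon and C4 with a vinyl placeholder, later turned into the benzyl group through a temporary γ-lactone that also differentiates the C3 carbonyls.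

Key step: step 2

Remark on locants: oxolane O1, C2 (aryl), C3 (OH, CH2OH), C4 (benzyl), C5; C9 is the hydroxymethyl carbon on C3 and C7' the benzylic carbon on C4.
Assumption: the (R,R) ligand is taken to give the C4 configuration drawn; if the sense of induction is the opposite, the (S,S) ligand is used and nothing else changes.

Step 1
Reactants: 1 4-(benzyloxy)-3-methoxybenzaldehyde; 2 2,2-dimethyl-1,3-dioxane-4,6-dione (Meldrum's acid)
Product: 3 5-[[4-(benzyloxy)-3-methoxyphenyl]methylidene]-2,2-dimethyl-1,3-dioxane-4,6-dione
Conditions: piperidinium acetate (10 mol%), EtOH, rt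
Reagents that add atoms: none
Why: Knoevenagel condensation of an aromatic aldehyde with the acidic methylene of Meldrum's acid; the two carbonyl arms are identical, so no alkene isomer arises.

Step 2
Reactants: 3 benzylidene Meldrum's acid; 4 2-vinyloxirane (racemic)
Product: 6 (1R,4R)-1-[4-(benzyloxy)-3-methoxyphenyl]-8,8-dimethyl-4-vinyl-2,7,9-trioxaspiro[4.5]decane-6,10-dione (aryl and vinyl trans), via allylpalladium enolate zwitterion 5 (not isolated)
Conditions: Pd2(dba)3·CHCl3 (2.5 mol%), (R,R)-DACH-phenyl Trost ligand (7.5 mol%), THF, 0 °C to rt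
Reagents that add atoms: none
Why: Zerovalent palladium ionises the allylic C–O bond of 4 to a zwitterionic π-allylpalladium alkoxide, whose oxygen adds reversibly to the benzylidene carbon of 3 (O1–C2) to give enolate 5; the enolate carbon then attacks the internal allyl terminus (C3–C4) and releases the catalyst. The closest known reaction type is the palladium-catalysed formal (3+2) cycloaddition of vinyl epoxides with doubly activated alkenes, run as a dynamic kinetic asymmetric transformation because the π-allyl faces interconvert faster than the ring closes. The oxolane closes in a 5-exo mode by allylic alkylation at the substituted terminus, the seven-membered alternative through the distal terminus being disfavoured. C4 is set by the chiral ligand, which selects the allyl face attacked by the enolate; C2 is set relative to C4 in the same ring closure, with the aryl group trans to the vinyl group across the bulky spiro centre; C3 is not yet a stereocentre. The step needs conjugate addition of the alkoxide rather than acyl attack on the dioxanedione, which the reversibility of both additions and the irreversible C–C bond formation should secure. It also needs trans diastereoselectivity, which is the least certain point of the route.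

Step 3
Reactants: 6 spiro cycloadduct
Product: 7 (1R,4R)-1-[4-(benzyloxy)-3-methoxyphenyl]-8,8-dimethyl-6,10-dioxo-2,7,9-trioxaspiro[4.5]decane-4-carbaldehyde
Conditions: O3, CH2Cl2, −78 °C; then PPh3, −78 °C to rt
Reagents that add atoms: ozone, [O-][O+]=O
Why: Ozonolysis with reductive work-up cleaves the only alkene to the aldehyde; cold, neutral handling should keep the C4 stereocentre next to the formyl group intact.

Step 4
Reactants: 7 aldehyde; 8 1-(benzyloxy)-4-bromo-2-methoxybenzene
Product: 11 (1S,5R,8S)-4,8-bis[4-(benzyloxy)-3-methoxyphenyl]-3,7-dioxabicyclo[3.3.0]octan-2-one (cis-fused; 8-aryl exo; epimers at the benzylic lactone carbon), via arylmagnesium bromide 9 (not isolated), via lactone carboxylic acid 10 (not isolated)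
Conditions: 8, Mg, THF, rt; then 7, THF, −78 to 0 °C; aq. HCl; then toluene, 100 °C
Reagents that add atoms: none
Why: Grignard addition to the aldehyde gives an alkoxide that acylates itself with the syn carbonyl of the spiro dioxanedione (lactonisation with loss of acetone), which tells the two C3 carbonyls apart; the malonic-type acid 10 then decarboxylates on heating and is protonated to the cis-fused lactone, so C3 is fixed by the ring fusion, while the new benzylic centre is uncontrolled and is removed in step 6.

Step 5
Reactants: 11 cis-fused lactone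
Product: 12 (1R,5R,8R)-4,8-bis[4-(benzyloxy)-3-methoxyphenyl]-1-hydroxy-3,7-dioxabicyclo[3.3.0]octan-2-one
Conditions: KN(SiMe3)2, THF, −78 °C; then 2-(phenylsulfonyl)-3-phenyloxaziridine, −78 °C; AcOH
Reagents that add atoms: 2-(phenylsulfonyl)-3-phenyloxaziridine, O=S(=O)(c1ccccc1)N1OC1c1ccccc1
Why: Electrophilic α-hydroxylation of the lactone enolate with an N-sulfonyloxaziridine; the ring-fusion enolate can only be attacked on the convex face, so the hydroxyl replaces the angular hydrogen with retention and the cis fusion (C3 relative to C4) is kept.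

Step 6
Reactants: 12 hydroxy lactone
Product: 13 (2R,3R,4S)-3-hydroxy-2-(4-hydroxy-3-methoxyphenyl)-4-[(4-hydroxy-3-methoxyphenyl)methyl]oxolane-3-carboxylic acid
Conditions: H2 (1 atm), 10% Pd/C, EtOAc/MeOH, rt, stopped after 3 equiv H2
Reagents that add atoms: none
Why: Hydrogenolysis cleaves the benzylic carboxylate C–O bond of the lactone (C7' becomes the CH2 of the benzyl group, its uncontrolled centre disappears) and both aryl benzyl ethers; the ring ether O1–C2 should survive because an alkoxide is a poorer leaving group than a carboxylate and C2 is shielded by the fully substituted C3.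

Step 7
Reactants: 13 hydroxy acid
Product: 14 (2R,3S,4S)-2-(4-hydroxy-3-methoxyphenyl)-4-[(4-hydroxy-3-methoxyphenyl)methyl]-3-(hydroxymethyl)oxolan-3-ol
Conditions: BH3·THF (excess), THF, 0 °C to rt; then MeOH
Reagents that add atoms: none
Why: Chemoselective borane reduction of the carboxylic acid to the primary alcohol; no stereocentre is touched and the phenols are regenerated on methanolysis.

**Compound list**

1 | 4-(benzyloxy)-3-methoxybenzaldehyde | O=Cc1ccc(OCc2ccccc2)c(OC)c1 | starting material
2 | 2,2-dimethyl-1,3-dioxane-4,6-dione (Meldrum's acid) | CC1(C)OC(=O)CC(=O)O1 | starting material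
3 | 5-[[4-(benzyloxy)-3-methoxyphenyl]methylidene]-2,2-dimethyl-1,3-dioxane-4,6-dione | CC1(C)OC(=O)C(=Cc2ccc(OCc3ccccc3)c(OC)c2)C(=O)O1 | intermediate
4 | 2-vinyloxirane (racemic) | C=CC1CO1 | starting material
5 | allylpalladium enolate zwitterion (oxa-Michael adduct, ligands omitted, one resonance form) | COc1cc(C(OC/C=C/C[Pd+])C2=C([O-])OC(C)(C)OC2=O)ccc1OCc1ccccc1 | intermediate (not isolated)
6 | (1R,4R)-1-[4-(benzyloxy)-3-methoxyphenyl]-8,8-dimethyl-4-vinyl-2,7,9-trioxaspiro[4.5]decane-6,10-dione | C=C[C@H]1CO[C@H](c2ccc(OCc3ccccc3)c(OC)c2)C14C(=O)OC(C)(C)OC4=O | intermediate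
7 | (1R,4R)-1-[4-(benzyloxy)-3-methoxyphenyl]-8,8-dimethyl-6,10-dioxo-2,7,9-trioxaspiro[4.5]decane-4-carbaldehyde | O=C[C@H]1CO[C@H](c2ccc(OCc3ccccc3)c(OC)c2)C14C(=O)OC(C)(C)OC4=O | intermediate
8 | 1-(benzyloxy)-4-bromo-2-methoxybenzene | COc1cc(Br)ccc1OCc1ccccc1 | starting material
9 | [4-(benzyloxy)-3-methoxyphenyl]magnesium bromide | COc1cc([Mg]Br)ccc1OCc1ccccc1 | intermediate (not isolated)
10 | cis-fused 4,8-bis[4-(benzyloxy)-3-methoxyphenyl]-2-oxo-3,7-dioxabicyclo[3.3.0]octane-1-carboxylic acid (8-aryl exo; epimers at the benzylic lactone carbon) | COc1cc(ccc1OCc1ccccc1)C3[C@H]2CO[C@H](c4ccc(OCc5ccccc5)c(OC)c4)[C@@]2(C(=O)O)C(=O)O3 | intermediate (not isolated)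
11 | (1S,5R,8S)-4,8-bis[4-(benzyloxy)-3-methoxyphenyl]-3,7-dioxabicyclo[3.3.0]octan-2-one (epimers at the benzylic lactone carbon) | COc1cc(ccc1OCc1ccccc1)C3[C@H]2CO[C@H](c4ccc(OCc5ccccc5)c(OC)c4)[C@H]2C(=O)O3 | intermediate
12 | (1R,5R,8R)-4,8-bis[4-(benzyloxy)-3-methoxyphenyl]-1-hydroxy-3,7-dioxabicyclo[3.3.0]octan-2-one (epimers at the benzylic lactone carbon) | COc1cc(ccc1OCc1ccccc1)C3[C@H]2CO[C@H](c4ccc(OCc5ccccc5)c(OC)c4)[C@@]2(O)C(=O)O3 | intermediate
13 | (2R,3R,4S)-3-hydroxy-2-(4-hydroxy-3-methoxyphenyl)-4-[(4-hydroxy-3-methoxyphenyl)methyl]oxolane-3-carboxylic acid | COc1cc(C[C@H]2CO[C@H](c3ccc(O)c(OC)c3)[C@@]2(O)C(=O)O)ccc1O | intermediate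
14 | (2R,3S,4S)-2-(4-hydroxy-3-methoxyphenyl)-4-[(4-hydroxy-3-methoxyphenyl)methyl]-3-(hydroxymethyl)oxolan-3-ol | COc1cc(C[C@H]2CO[C@H](c3ccc(O)c(OC)c3)[C@@]2(O)CO)ccc1O | target

Total step count: 7. Longest linear sequence: 7 steps (1 → 3 → 6 → 7 → 11 → 12 → 13 → 14).

**Steps most likely to fail**

Step 2. The ring-closing allylic alkylation may show poor facial control at C2, so that the aryl group ends cis to the vinyl group. The fallback replaces kinetic catalyst control by thermodynamic control at a later stage; it sets out from compounds 3 and 4 and comes back at compound 11. The cis adduct, the C1 epimer of 6, cis spiro adduct F1, is not discarded. Ozonolysis as in step 3 should give the epimeric aldehyde F2. Grignard addition and lactonisation as in step 4 should give the endo-aryl lactone acid F3, and decarboxylation the endo-aryl lactone F4. F4 is then equilibrated with DBU (toluene, 60 °C): the lactone enolate opens the oxolane by β-elimination of O1 to an α-arylidene lactone alkoxide, which recloses by oxa-Michael addition. The exo-aryl isomer 11, free of the clash between the aryl group and the lactone on the concave face, should accumulate, though the energy difference may be small.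

Step 6. Hydrogenolysis may run on after the phenols are unmasked and cleave the second benzylic C–O bond (O1–C2), opening the oxolane. The fallback replaces hydrogenolytic lactone opening by nucleophilic opening and radical reduction; it sets out from compound 12 and comes back at compound 13. Sodium phenylselenide (from (PhSe)2 and NaBH4, DMF, 110 °C) opens the lactone by SN2 attack at the benzylic lactone carbon and leaves the ring ether alone, giving the seleno acid F7. Bu3SnH with AIBN (benzene, 80 °C) exchanges selenium for hydrogen and gives the dibenzyl ether of 13, hydroxy acid dibenzyl ether F8. The two aryl benzyl ethers are then removed by brief hydrogenolysis over Pd/C, which they undergo much faster than the hindered ring ether.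

Step 5. The lactone enolate may lose the ring oxygen by β-elimination (retro-oxa-Michael opening of the oxolane) faster than it takes up oxygen at the hindered angular carbon, which would also scramble C2. The fallback replaces enolate chemistry by a radical decarboxylative hydroxylation; it sets out from compound 10 (isolated by leaving out the heating stage of step 4) and comes back at compound 12. Acid 10 is coupled with 1-hydroxypyridine-2(1H)-thione (DCC, DMAP, CH2Cl2, dark) to the O-acyl thiohydroxamate, Barton ester F5. Irradiation under oxygen with tert-butyl thiol (toluene, 0 °C) should give, by decarboxylation and oxygen capture of the ring-fusion radical on the convex face, the angular hydroperoxide F6. PPh3 reduces F6 to 12; the cis ring fusion enforces the same C3 configuration.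

Further compounds
F1 | step 2 | C1 epimer of 6 (aryl and vinyl cis) | C=C[C@H]1CO[C@@H](c2ccc(OCc3ccccc3)c(OC)c2)C14C(=O)OC(C)(C)OC4=O
F2 | step 2 | C1 epimer of 7 | O=C[C@H]1CO[C@@H](c2ccc(OCc3ccccc3)c(OC)c2)C14C(=O)OC(C)(C)OC4=O
F3 | step 2 | C8 epimer of 10 (8-aryl endo) | COc1cc(ccc1OCc1ccccc1)C3[C@H]2CO[C@@H](c4ccc(OCc5ccccc5)c(OC)c4)[C@@]2(C(=O)O)C(=O)O3
F4 | step 2 | C8 epimer of 11 (8-aryl endo) | COc1cc(ccc1OCc1ccccc1)C3[C@H]2CO[C@@H](c4ccc(OCc5ccccc5)c(OC)c4)[C@H]2C(=O)O3
F5 | step 5 | O-acyl thiohydroxamate (Barton ester) of acid 10 | COc1cc(ccc1OCc1ccccc1)C3[C@H]2CO[C@H](c4ccc(OCc5ccccc5)c(OC)c4)[C@@]2(C(=O)ON6C=CC=CC6=S)C(=O)O3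
F6 | step 5 | angular hydroperoxide corresponding to 12 | COc1cc(ccc1OCc1ccccc1)C3[C@H]2CO[C@H](c4ccc(OCc5ccccc5)c(OC)c4)[C@@]2(OO)C(=O)O3
F7 | step 6 | 2-[4-(benzyloxy)-3-methoxyphenyl]-4-[[4-(benzyloxy)-3-methoxyphenyl](phenylselanyl)methyl]-3-hydroxyoxolane-3-carboxylic acid | COc1cc(ccc1OCc1ccccc1)C([Se]c1ccccc1)[C@H]2CO[C@H](c3ccc(OCc4ccccc4)c(OC)c3)[C@@]2(O)C(=O)O
F8 | step 6 | dibenzyl ether of 13 | COc1cc(C[C@H]2CO[C@H](c3ccc(OCc4ccccc4)c(OC)c3)[C@@]2(O)C(=O)O)ccc1OCc1ccccc1
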